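The target is the meso (2R,3S,4R,5S) 2,5-diaryl-3,4-bis(acetoxymethyl)oxolane. Both aryl groups lie on one face and both CH2OAc arms on the other (2,3-trans, 3,4-cis, 4,5-trans), so racemic intermediates of the right relative configuration suffice.
Enabling feature: C3 and C4 are adjacent ring carbons that each carry a CH2O arm (C3a, C4a). A radical at C3 tied through C2–O1–C5 to a C4=C4a double bond is a 3-oxa-5-hexenyl radical, and its 5-exo closure is the oxolane ring itself.
Cuts, in retrosynthetic order: the O-benzyl and O-acetyl bonds, C4a–O (back to C4a–B), C3–C4 (radical ring closure), C4a–B (alkyne hydroboration), O1–C2 together with C3–Br (alkoxybromination of a cinnamate), C4–C5 (acetylide addition) and C2=C3 (olefination). Both halves come from 3,4-bis(benzyloxy)benzaldehyde.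
Forward: the two aryl-C3 halves are joined at O1–C2, boron is placed on C4a, and the oxolane ring closes at C3–C4. A temporary cis-fused γ-lactone ring then forms between C3a and the new C4a–OH and is reduced open again; acetylation and debenzylation finish the route.
C3a is carried as an ethyl ester. The ester directs the alkoxybromination, cannot act as a neighbouring group the way an allylic acetate could, weakens the C3–Br bond, and later secures and reports the 3,4-cis relationship through lactone formation.
Stereochemistry: C5 arises racemic, the C2/C5 pairing (aryls cis) is selected by separating the ether diastereomers, C3 and C4 are set in the chair-like cyclisation transition state, and no strong acid is used afterwards.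
Key step: step 5

Remark on the chemistry: because the target is meso, all chiral intermediates are made as racemates (names and SMILES show one enantiomer); the locants O1, C2–C5, C3a and C4a of the target are used for the same atoms throughout, and Ar = 3,4-bis(benzyloxy)phenyl.

Step 1
Reactants: 1 3,4-bis(benzyloxy)benzaldehyde; 2 ethynylmagnesium bromide
Product: 3 rac-(1S)-1-Ar-prop-2-yn-1-ol
Conditions: HC≡CMgBr (1.3 equiv), THF, 0 °C → rt; aqueous work-up
Reagents that add atoms: ethynylmagnesium bromide 2, C#C[Mg]Br
Why: 1,2-addition of an alkynyl Grignard reagent to a non-enolisable aromatic aldehyde is reliable, forms C4–C5 and creates C5 as a racemate, which is all a meso target requires.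

Step 2
Reactants: 1 3,4-bis(benzyloxy)benzaldehyde; 4 triethyl phosphonoacetate
Product: 5 ethyl (2E)-3-Ar-prop-2-enoate
Conditions: NaH, THF, 0 °C → rt
Reagents that add atoms: triethyl phosphonoacetate 4, CCOC(=O)CP(=O)(OCC)OCC
Why: Horner–Wadsworth–Emmons olefination of an aromatic aldehyde with a stabilised phosphonate anion forms C2=C3 with high E selectivity.

Step 3
Reactants: 5 ethyl (2E)-3-Ar-prop-2-enoate; 3 rac-(1S)-1-Ar-prop-2-yn-1-ol
Product: 6 rac-ethyl (2S,3S)-3-Ar-3-{[(1S)-1-Ar-prop-2-yn-1-yl]oxy}-2-bromopropanoate
Conditions: 3 (3 equiv, excess recovered), NBS (1.1 equiv), 4 Å MS, CH2Cl2, −20 °C → rt, dark; diastereomers separated on SiO2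
Reagents that add atoms: N-bromosuccinimide, O=C1CCC(=O)N1Br
Why: this is the intermolecular alkoxybromination (bromoetherification) known for electron-rich cinnamates with NBS and propargylic alcohols, in which the 4-benzyloxy group and the ester together send the alcohol to benzylic C2 and bromine to C3 by anti addition while the alkyne stays inert; C2 forms without control relative to C5, so the (3S,1′S)/(3R,1′R) pairing must be separated by chromatography, and the C3 configuration does not matter because step 5 erases it.

Step 4
Reactants: 6 rac-ethyl (2S,3S)-3-Ar-3-{[(1S)-1-Ar-prop-2-yn-1-yl]oxy}-2-bromopropanoate; 7 pinacolborane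
Product: 8 rac-ethyl (2S,3S)-3-Ar-3-{[(1S,2E)-1-Ar-3-(pinacolboryl)prop-2-en-1-yl]oxy}-2-bromopropanoate
Conditions: HBpin (1.5 equiv), Cy2BH (10 mol %), THF, rt, Ar
Reagents that add atoms: pinacolborane 7, CC1(C)OBOC1(C)C
Why: dialkylborane-catalysed syn hydroboration of a terminal alkyne with pinacolborane places boron on terminal C4a and gives the E-alkenylboronate, and the neutral room-temperature conditions spare the base-sensitive α-bromo-β-alkoxy ester and the benzyl ethers.

Step 5
Reactants: 8 rac-ethyl (2S,3S)-3-Ar-3-{[(1S,2E)-1-Ar-3-(pinacolboryl)prop-2-en-1-yl]oxy}-2-bromopropanoate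
Product: 9 rac-ethyl (2R,3R,4S,5S)-2,5-di-Ar-4-[(pinacolboryl)methyl]oxolane-3-carboxylate (aryls cis to each other; ester and CH2B arm cis to each other and trans to the aryls)
Conditions: Bu3SnH (1.3 equiv) + AIBN (0.2 equiv) by syringe pump over 6 h, PhH (0.01 M), 80 °C
Reagents that add atoms: none
Why: Bu3Sn• abstracts bromine from the α-bromo ester 8, the ester-stabilised C3 radical adds to C4 of the E-alkenylboronate to form C3–C4, and the α-boryl radical left at C4a takes hydrogen from Bu3SnH and so carries the chain. The closest known reaction type is the tin hydride cyclisation of β-bromo ethers (Ueno–Stork type), established for 2-bromo-3-aryl-3-(allyloxy or propargyloxy)propanoates, combined with the known use of alkenyl pinacolboronates as radical acceptors. The oxolane ring closes 5-exo-trig from a 3-oxa-5-hexenyl radical, whereas 6-endo attack at C4a is geometrically less favourable and would give up the boron-stabilised radical. C4 is controlled by the chair-like transition state in which the aryl groups on C2 and C5 of this diastereomer are both pseudo-equatorial, so the C4a arm ends trans to both. C3 is controlled by the adjacent C2 aryl group, which keeps the ester on the opposite face (2,3-trans) and therefore cis to the C4a arm, the same sense as the intrinsic cis preference of 1-substituted 5-hexenyl radicals. The step needs ring closure to outrun hydrogen transfer and bromine abstraction to outrun stannyl radical addition to the C=C bond, which the short C–O bonds and two branch points of the tether, the weak C–Br bond next to the ester and the slow addition of Bu3SnH at high dilution should secure.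

Step 6
Reactants: 9 rac-ethyl (2R,3R,4S,5S)-2,5-di-Ar-4-[(pinacolboryl)methyl]oxolane-3-carboxylate
Product: 11 rac-(3aR,4S,6R,6aR)-4,6-di-Ar-tetrahydro-1H,3H-furo[3,4-c]furan-1-one, via hydroxy ester 10 (not isolated)
Conditions: NaBO3·4H2O (4 equiv), THF/H2O 1:1, rt; then PPTS (cat.), CH2Cl2, rt
Reagents that add atoms: sodium perborate (NaBO3·4H2O), [Na+].[Na+].O[B-]1(O)OO[B-](O)(O)OO1
Why: perborate oxidation of the primary C–B bond (1,2-shift from boron to oxygen) is mild enough for the ester, and the cis-disposed CH2OH and ester groups then close the cis-fused γ-lactone, a closure that a 3,4-trans isomer cannot undergo, so the step also purifies the stereochemical series.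

Step 7
Reactants: 11 rac-(3aR,4S,6R,6aR)-4,6-di-Ar-tetrahydro-1H,3H-furo[3,4-c]furan-1-one
Product: 12 meso-[(2R,3S,4R,5S)-2,5-di-Ar-oxolane-3,4-diyl]dimethanol
Conditions: LiAlH4, THF, 0 °C; H2O, 15% aq NaOH, H2O
Reagents that add atoms: none
Why: hydride reduction of a γ-lactone to the 1,4-diol touches neither the four stereocentres nor the benzyl ethers and gives a product that is now meso; the work-up is kept non-acidic because the diol could otherwise rearrange through benzylic cations.

Step 8
Reactants: 12 meso-[(2R,3S,4R,5S)-2,5-di-Ar-oxolane-3,4-diyl]dimethanol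
Product: 13 meso-[(2R,3S,4R,5S)-2,5-di-Ar-oxolane-3,4-diyl]bis(methylene) diacetate
Conditions: Ac2O, pyridine, DMAP (cat.), CH2Cl2, 0 °C → rt
Reagents that add atoms: acetic anhydride, CC(=O)OC(C)=O
Why: DMAP-catalysed acylation of two equivalent primary alcohols is routine and has to precede debenzylation, since free catechol hydroxyls would otherwise be acetylated as well.

Step 9
Reactants: 13 meso-[(2R,3S,4R,5S)-2,5-di-Ar-oxolane-3,4-diyl]bis(methylene) diacetate
Product: 14 [(2R,3S,4R,5S)-2,5-bis(3,4-dihydroxyphenyl)oxolane-3,4-diyl]bis(methylene) diacetate (CNP0416169.1)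
Conditions: H2 (1 atm), 10% Pd/C, EtOAc/THF, rt, stopped at full debenzylation; filtration under Ar
Reagents that add atoms: none
Why: catalytic hydrogenolysis cleaves aryl benzyl ethers faster than the hindered ring C–O bonds at C2 and C5, as in its routine use on benzyl-protected 2,5-diaryloxolane lignans, provided neutral solvent, one atmosphere of H2 and prompt termination are used, and the acetates are inert.

Compound list
1 | 3,4-bis(benzyloxy)benzaldehyde | O=Cc1ccc(OCc2ccccc2)c(OCc2ccccc2)c1 | starting material
2 | ethynylmagnesium bromide | C#C[Mg]Br | starting material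
3 | rac-(1S)-1-[3,4-bis(benzyloxy)phenyl]prop-2-yn-1-ol | O[C@H](c1ccc(OCc2ccccc2)c(OCc2ccccc2)c1)C#C | intermediate
4 | triethyl phosphonoacetate | CCOC(=O)CP(=O)(OCC)OCC | starting material
5 | ethyl (2E)-3-[3,4-bis(benzyloxy)phenyl]prop-2-enoate | CCOC(=O)/C=C/c1ccc(OCc2ccccc2)c(OCc2ccccc2)c1 | intermediate
6 | rac-ethyl (2S,3S)-3-[3,4-bis(benzyloxy)phenyl]-3-{[(1S)-1-[3,4-bis(benzyloxy)phenyl]prop-2-yn-1-yl]oxy}-2-bromopropanoate | CCOC(=O)[C@@H](Br)[C@H](c1ccc(OCc2ccccc2)c(OCc2ccccc2)c1)O[C@H](c1ccc(OCc2ccccc2)c(OCc2ccccc2)c1)C#C | intermediate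
7 | pinacolborane (4,4,5,5-tetramethyl-1,3,2-dioxaborolane) | CC1(C)OBOC1(C)C | starting material
8 | rac-ethyl (2S,3S)-3-[3,4-bis(benzyloxy)phenyl]-3-{[(1S,2E)-1-[3,4-bis(benzyloxy)phenyl]-3-(4,4,5,5-tetramethyl-1,3,2-dioxaborolan-2-yl)prop-2-en-1-yl]oxy}-2-bromopropanoate | CCOC(=O)[C@@H](Br)[C@H](c1ccc(OCc2ccccc2)c(OCc2ccccc2)c1)O[C@H](c1ccc(OCc2ccccc2)c(OCc2ccccc2)c1)/C=C/B1OC(C)(C)C(C)(C)O1 | intermediate
9 | rac-ethyl (2R,3R,4S,5S)-2,5-bis[3,4-bis(benzyloxy)phenyl]-4-[(4,4,5,5-tetramethyl-1,3,2-dioxaborolan-2-yl)methyl]oxolane-3-carboxylate | CCOC(=O)[C@@H]1[C@H](CB2OC(C)(C)C(C)(C)O2)[C@@H](c2ccc(OCc3ccccc3)c(OCc3ccccc3)c2)O[C@H]1c1ccc(OCc2ccccc2)c(OCc2ccccc2)c1 | intermediate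
10 | rac-ethyl (2R,3R,4R,5S)-2,5-bis[3,4-bis(benzyloxy)phenyl]-4-(hydroxymethyl)oxolane-3-carboxylate | CCOC(=O)[C@@H]1[C@H](CO)[C@@H](c2ccc(OCc3ccccc3)c(OCc3ccccc3)c2)O[C@H]1c1ccc(OCc2ccccc2)c(OCc2ccccc2)c1 | intermediate
11 | rac-(3aR,4S,6R,6aR)-4,6-bis[3,4-bis(benzyloxy)phenyl]tetrahydro-1H,3H-furo[3,4-c]furan-1-one | O=C1OC[C@H]2[C@@H]1[C@H](c1ccc(OCc3ccccc3)c(OCc3ccccc3)c1)O[C@@H]2c1ccc(OCc2ccccc2)c(OCc2ccccc2)c1 | intermediate
12 | meso-{(2R,3S,4R,5S)-2,5-bis[3,4-bis(benzyloxy)phenyl]oxolane-3,4-diyl}dimethanol | OC[C@@H]1[C@H](CO)[C@@H](c2ccc(OCc3ccccc3)c(OCc3ccccc3)c2)O[C@H]1c1ccc(OCc2ccccc2)c(OCc2ccccc2)c1 | intermediate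
13 | meso-{(2R,3S,4R,5S)-2,5-bis[3,4-bis(benzyloxy)phenyl]oxolane-3,4-diyl}bis(methylene) diacetate | CC(=O)OC[C@@H]1[C@H](COC(C)=O)[C@@H](c2ccc(OCc3ccccc3)c(OCc3ccccc3)c2)O[C@H]1c1ccc(OCc2ccccc2)c(OCc2ccccc2)c1 | intermediate
14 | {(2R,3S,4R,5S)-2,5-bis(3,4-dihydroxyphenyl)oxolane-3,4-diyl}bis(methylene) diacetate (CNP0416169.1, meso) | CC(=O)OC[C@@H]1[C@H](COC(C)=O)[C@@H](c2ccc(O)c(O)c2)O[C@H]1c1ccc(O)c(O)c1 | target

Total step count: 9.
Longest linear sequence: 8 steps (1 → 5 → 6 → 8 → 9 → 11 → 12 → 13 → 14; the branch through 3 is equally long).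

Risk 1, step 3. The hindered secondary alcohol may trap the bromonium or benzylic cation too slowly. Ring bromination of the electron-rich arenes or trapping by traces of water could then take over, and the pairing of the two racemic partners is statistical in any case.
- The fallback sets out from 5 and 3 and comes back at 6. It closes the ether at the other C–O bond, O1–C5.
- Cinnamate 5 is treated with NBS in aqueous THF to give the anti bromohydrin rac-ethyl (2S,3S)-3-[3,4-bis(benzyloxy)phenyl]-2-bromo-3-hydroxypropanoate F1, so that NBS never meets 3.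
- Alcohol 3 is converted with Cl3CCN and catalytic DBU into rac-(1S)-1-[3,4-bis(benzyloxy)phenyl]prop-2-yn-1-yl 2,2,2-trichloroacetimidate F2.
- F1 is then O-alkylated by F2 under catalytic TMSOTf in CH2Cl2 at −40 °C. This is an acid-catalysed imidate alkylation through the aryl- and alkynyl-stabilised C5 cation. It should give 6 together with its C5 epimer, which are separated as before.
- If that separation proves impractical in either version, the mixture can be carried forward. Only the aryl-cis series is expected to reach a 3,4-cis hydroxy ester and hence lactone 11, which differs strongly in polarity from uncyclised hydroxy esters.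

Risk 2, step 5. Poor facial selectivity at the planar, ester-conjugated C3 radical is the most likely shortfall: the ester would end cis to the C2 aryl group and trans to the C4 arm. Reduction of the radical before ring closure is the second concern.
- The fallback sets out from 8 and comes back at 11. It replaces kinetic control at C3 by thermodynamic control.
- The cyclisation is run as described and the C3 epimer rac-ethyl (2R,3S,4S,5S)-2,5-bis[3,4-bis(benzyloxy)phenyl]-4-[(4,4,5,5-tetramethyl-1,3,2-dioxaborolan-2-yl)methyl]oxolane-3-carboxylate F3 is not removed.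
- NaBO3 oxidation converts it into the 3,4-trans hydroxy ester rac-ethyl (2R,3S,4R,5S)-2,5-bis[3,4-bis(benzyloxy)phenyl]-4-(hydroxymethyl)oxolane-3-carboxylate F4, which cannot lactonise.
- Catalytic NaOEt in EtOH/THF then equilibrates the ester-bearing carbon through its enolate. Material that reaches the cis isomer 10 closes to lactone 11 after neutralisation and the PPTS treatment of step 6.
- Lactone 11 combines the 2,3-trans and the cis-fused arrangements and is therefore the preferred isomer. β-Elimination of O1 from the enolate would be the reverse of a 5-endo-trig closure and should stay slow.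

Risk 3, step 9. Over-reduction is the concern. Hydrogenolysis of the ring bonds C2–O1 and C5–O1, both benzylic and activated by a para oxygen, may compete with O-debenzylation, and the free catechols may oxidise in air during isolation.
- The fallback sets out from 13 and comes back at 14. It is a non-reductive debenzylation with BCl3 and pentamethylbenzene as benzyl cation scavenger in CH2Cl2 at −78 °C, conditions that spare primary acetates.
- Any reversible ionisation at C2 or C5 should return the same isomer, because each aryl group already sits trans to its neighbour.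
- This fallback makes no new compound (entry F0).

Further compounds
F1 | step 3 | rac-ethyl (2S,3S)-3-[3,4-bis(benzyloxy)phenyl]-2-bromo-3-hydroxypropanoate | CCOC(=O)[C@@H](Br)[C@H](c1ccc(OCc2ccccc2)c(OCc2ccccc2)c1)O
F2 | step 3 | rac-(1S)-1-[3,4-bis(benzyloxy)phenyl]prop-2-yn-1-yl 2,2,2-trichloroacetimidate | N=C(O[C@H](c1ccc(OCc2ccccc2)c(OCc2ccccc2)c1)C#C)C(Cl)(Cl)Cl
F3 | step 5 | rac-ethyl (2R,3S,4S,5S)-2,5-bis[3,4-bis(benzyloxy)phenyl]-4-[(4,4,5,5-tetramethyl-1,3,2-dioxaborolan-2-yl)methyl]oxolane-3-carboxylate | CCOC(=O)[C@H]1[C@H](CB2OC(C)(C)C(C)(C)O2)[C@@H](c2ccc(OCc3ccccc3)c(OCc3ccccc3)c2)O[C@H]1c1ccc(OCc2ccccc2)c(OCc2ccccc2)c1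
F4 | step 5 | rac-ethyl (2R,3S,4R,5S)-2,5-bis[3,4-bis(benzyloxy)phenyl]-4-(hydroxymethyl)oxolane-3-carboxylate | CCOC(=O)[C@H]1[C@H](CO)[C@@H](c2ccc(OCc3ccccc3)c(OCc3ccccc3)c2)O[C@H]1c1ccc(OCc2ccccc2)c(OCc2ccccc2)c1
F0 | step 9 | none | none
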